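**Strategy.** The route rests on cutting the bond between the alkene carbon C1 of the indane five-membered ring and the aromatic carbon C7a of the fused resorcinol ring A. C7a is meta to both ring A oxygens, so it is reached as an aryl bromide, not by Friedel–Crafts chemistry. One palladium-catalysed reductive Heck cyclisation (5-exo-dig carbopalladation, then hydride capture) of an o-bromoaryl alkyne closes the indane ring and fixes the E-benzylidene geometry by syn addition. The precursor is an acyclic diaryl alkyne assembled by Sonogashira union of an enantioenriched dihydrobenzofuran iodide with a terminal alkyne whose two stereocentres come from an amine-catalysed o-quinone methide annulation through a temporary lactol ring.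

Key step: step 14

Locants: indane unit C1 (alkylidene carbon), C2 (bears the 3,5-dihydroxyphenyl group), C3 (bears the 4-hydroxyphenyl group), C3a/C7a (fusion carbons); ring A is the fused resorcinol ring.

Assumption: Rh2(R-PTAD)4 is taken to give the (3R) dihydrobenzofuran series in step 10; if the sense of induction is the opposite, Rh2(S-PTAD)4 is used and nothing else changes.

**Step 1**
Reactants: 1 1,3-bis(benzyloxy)-5-bromobenzene
Product: 2 2,4-bis(benzyloxy)-6-bromobenzaldehyde
Conditions: POCl3 (1.5 equiv), DMF, 0 → 80 °C; ice-water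
Reagents that add atoms: N,N-dimethylformamide CN(C)C=O; water O
Why: Vilsmeier–Haack formylation should occur para to one benzyloxy group and ortho to the other, next to bromine, in preference to the position flanked by both ethers, and the minor isomer should be removable by crystallisation.

**Step 2**
Reactants: 2 2,4-bis(benzyloxy)-6-bromobenzaldehyde
Product: 3 4-(benzyloxy)-2-bromo-6-hydroxybenzaldehyde
Conditions: BCl3 (1.1 equiv), CH2Cl2, −78 → 0 °C; H2O
Reagents that add atoms: none
Why: BCl3 chelates the aldehyde oxygen and the ortho ether oxygen, so only the ortho benzyl ether should be cleaved (chelation-controlled dealkylation).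

**Step 3**
Reactants: 3 4-(benzyloxy)-2-bromo-6-hydroxybenzaldehyde; 4 [4-(benzyloxy)phenyl]magnesium bromide
Product: 5 rac-5-(benzyloxy)-2-{[4-(benzyloxy)phenyl](hydroxy)methyl}-3-bromophenol
Conditions: 4 (2.5 equiv), THF, −40 → 0 °C; pH 7 buffer quench
Reagents that add atoms: none
Why: Grignard 1,2-addition, in which one equivalent deprotonates the phenol and the next adds to the aldehyde while the aryl bromide stays intact; the racemic carbinol centre is erased in step 6.

**Step 4**
Reactants: 5 rac-5-(benzyloxy)-2-{[4-(benzyloxy)phenyl](hydroxy)methyl}-3-bromophenol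
Product: 6 rac-5-(benzyloxy)-2-{[4-(benzyloxy)phenyl](4-methylbenzenesulfonyl)methyl}-3-bromophenol
Conditions: 4-methylbenzenesulfinic acid (1.5 equiv), CH2Cl2, rt
Reagents that add atoms: 4-methylbenzenesulfinic acid Cc1ccc(cc1)S(=O)O
Why: The electron-rich o-hydroxybenzhydrol ionises under mild acid and the cation is captured at sulfur by the sulfinate (SN1-type substitution), giving a bench-stable o-quinone methide precursor.

**Step 5**
Reactants: 7 rac-2-[3,5-bis(benzyloxy)phenyl]oxirane
Product: 8 [3,5-bis(benzyloxy)phenyl]acetaldehyde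
Conditions: BF3·OEt2 (0.2 equiv), CH2Cl2, −20 °C, 15 min; used crude
Reagents that add atoms: none
Why: Meinwald rearrangement, in which Lewis acid opening at the benzylic carbon and a 1,2-hydride shift should give the arylacetaldehyde, taken on at once because it self-condenses.

**Step 6**
Reactants: 6 rac-5-(benzyloxy)-2-{[4-(benzyloxy)phenyl](4-methylbenzenesulfonyl)methyl}-3-bromophenol; 8 [3,5-bis(benzyloxy)phenyl]acetaldehyde
Product: 10 (3S,4S)-7-(benzyloxy)-4-[4-(benzyloxy)phenyl]-3-[3,5-bis(benzyloxy)phenyl]-5-bromo-3,4-dihydro-2H-chromen-2-ol, via o-quinone methide 9 (not isolated)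
Conditions: 8 (2 equiv), (S)-2-[diphenyl(trimethylsilyloxy)methyl]pyrrolidine (20 mol %), Na2CO3 (1.2 equiv), CHCl3, 0 °C → rt; aqueous work-up
Reagents that add atoms: none
Why: Base-induced loss of sulfinate gives o-quinone methide 9, which should be caught by the (E)-enamine of 8 in an enamine Michael addition/hemiaminal closure (amine-catalysed formal [4+2] annulation); the diphenyl(silyloxy)methyl group shields one enamine face and sets the aryl-bearing centre by the usual model for this catalyst, and synclinal approach to the quinone methide with its aryl group anti to the carbonyl (the syn geometry blocks the methide terminus) sets the benzhydryl centre, so hydrolysis should give the trans-diequatorial lactol.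

**Step 7**
Reactants: 10 (3S,4S)-lactol
Product: 12 1,5-bis(benzyloxy)-2-{(1S,2R)-1-[4-(benzyloxy)phenyl]-2-[3,5-bis(benzyloxy)phenyl]but-3-yn-1-yl}-3-bromobenzene, via phenol alkyne 11 (not isolated)
Conditions: dimethyl (1-diazo-2-oxopropyl)phosphonate (1.5 equiv), K2CO3 (3 equiv), MeOH/THF, 0 °C → rt; then BnBr (1.5 equiv), DMF, rt
Reagents that add atoms: dimethyl (1-diazo-2-oxopropyl)phosphonate CC(=O)C(=[N+]=[N-])P(=O)(OC)OC; benzyl bromide BrCc1ccccc1
Why: Ohira–Bestmann (Seyferth–Gilbert) homologation acts on the ring-opened hydroxy aldehyde, whose phenoxide charge should disfavour a second deprotonation at the aryl-bearing α-carbon so that this centre is kept, and the freed phenoxide is benzylated in the same flask (Williamson etherification).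

**Step 8**
Reactants: 13 5-bromo-2-fluorobenzonitrile; 14 [4-(benzyloxy)phenyl]methanol
Product: 15 2-{[4-(benzyloxy)phenyl]methoxy}-5-bromobenzonitrile
Conditions: NaH (1.1 equiv), DMF, 0 °C → rt
Reagents that add atoms: none
Why: SNAr displacement of fluoride, activated by the ortho nitrile, by the benzylic alkoxide.

**Step 9**
Reactants: 15 2-{[4-(benzyloxy)phenyl]methoxy}-5-bromobenzonitrile; 1 1,3-bis(benzyloxy)-5-bromobenzene
Product: 18 {[3,5-bis(benzyloxy)phenyl](2-{[4-(benzyloxy)phenyl]methoxy}-5-bromophenyl)methylidene}hydrazine, via aryl Grignard reagent 16 (not isolated), via ketimine 17 (not isolated)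
Conditions: 1 (1.5 equiv), Mg turnings, THF, 50 °C; 15, THF, 0 → 50 °C; MeOH; then N2H4·H2O (10 equiv), AcOH (cat.), EtOH, 60 °C
Reagents that add atoms: hydrazine NN
Why: Grignard addition to the nitrile, helped by chelation to the ortho ether oxygen, stops at the N-magnesio ketimine, and after methanol quench the N–H ketimine should undergo transimination with hydrazine more readily than the hindered ketone would condense.

**Step 10**
Reactants: 18 hydrazone
Product: 20 (2S,3R)-2-[4-(benzyloxy)phenyl]-3-[3,5-bis(benzyloxy)phenyl]-5-bromo-2,3-dihydro-1-benzofuran, via diazo compound 19 (not isolated)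
Conditions: MnO2 (8 equiv), CH2Cl2, rt, filter; Rh2(R-PTAD)4 (dirhodium tetrakis[(R)-(adamantan-1-yl)(phthalimido)acetate], 1 mol %), CH2Cl2, 0 °C → rt
Reagents that add atoms: none
Why: MnO2 dehydrogenates the hydrazone to the diaryldiazomethane, and the chiral dirhodium carboxylate should convert it into a donor/donor carbene that inserts into the ether-activated benzylic C–H bond (intramolecular 1,5 C–H insertion), the catalyst pocket fixing C3 and the concerted insertion placing the two aryl groups cis.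

**Step 11**
Reactants: 20 (2S,3R)-cis-dihydrobenzofuran bromide
Product: 21 (2R,3R)-2-[4-(benzyloxy)phenyl]-3-[3,5-bis(benzyloxy)phenyl]-5-bromo-2,3-dihydro-1-benzofuran
Conditions: BF3·OEt2 (1.2 equiv), CH2Cl2 (0.01 M), −40 → 0 °C; aq. NaHCO3
Reagents that add atoms: none
Why: The Lewis acid reversibly ionises the C2–O bond to a para-benzyloxy-stabilised benzylic cation, and reclosure under thermodynamic control should give the trans isomer while C3 is untouched (acid-mediated epimerisation).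

**Step 12**
Reactants: 21 (2R,3R)-trans-dihydrobenzofuran bromide
Product: 22 (2R,3R)-2-[4-(benzyloxy)phenyl]-3-[3,5-bis(benzyloxy)phenyl]-5-iodo-2,3-dihydro-1-benzofuran
Conditions: NaI (2 equiv), CuI (10 mol %), trans-N,N'-dimethylcyclohexane-1,2-diamine (20 mol %), 1,4-dioxane, 110 °C
Reagents that add atoms: sodium iodide [Na+].[I-]
Why: Copper-catalysed aromatic Finkelstein halogen exchange, driven by precipitation of NaBr, supplies the iodide that allows chemoselective coupling next to the ring A bromide.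

**Step 13**
Reactants: 12 terminal alkyne; 22 (2R,3R)-dihydrobenzofuran iodide
Product: 23 (2R,3R)-2-[4-(benzyloxy)phenyl]-3-[3,5-bis(benzyloxy)phenyl]-5-{(3S,4S)-4-[2,4-bis(benzyloxy)-6-bromophenyl]-4-[4-(benzyloxy)phenyl]-3-[3,5-bis(benzyloxy)phenyl]but-1-yn-1-yl}-2,3-dihydro-1-benzofuran
Conditions: PdCl2(PPh3)2 (3 mol %), CuI (5 mol %), iPr2NH/THF, rt, degassed
Reagents that add atoms: none
Why: Sonogashira coupling, in which oxidative addition into the carbon–iodine bond at room temperature should be far faster than into the hindered, electron-rich ring A carbon–bromine bond.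

**Step 14**
Reactants: 23 o-bromoaryl alkyne
Product: 24 (2R,3R)-5-{(E)-[(2S,3S)-4,6-bis(benzyloxy)-3-[4-(benzyloxy)phenyl]-2-[3,5-bis(benzyloxy)phenyl]-2,3-dihydro-1H-inden-1-ylidene]methyl}-2-[4-(benzyloxy)phenyl]-3-[3,5-bis(benzyloxy)phenyl]-2,3-dihydro-1-benzofuran
Conditions: Pd(OAc)2 (10 mol %), PPh3 (25 mol %), HCO2Na (1.5 equiv), Et4NCl (1 equiv), DMF, 90 °C
Reagents that add atoms: none
Why: Zerovalent palladium inserts into the ring A carbon–bromine bond and the arylpalladium bromide adds syn across the tethered alkyne, forming the C7a–C1 bond; bromide is then exchanged for formate, decarboxylation gives a vinylpalladium hydride, and reductive elimination with retention places hydrogen cis to ring A. The closest known reaction type is the reductive Heck (cyclisation–hydride capture) reaction of o-haloaryl alkynes. The only ring closed is the five-membered carbocycle of the indane, by 5-exo-dig carbopalladation. No stereocentre is created; the E geometry of the benzylidene follows from syn addition and stereoretentive hydride delivery, and C2 and C3 should stay intact because no palladium hydride persists to move the double bond into the ring. The step needs cyclisation to outrun direct formate reduction of the arylpalladium species and 5-exo to beat 6-endo closure; the two-atom tether with its trans diaryl substituents holds the alkyne next to palladium, and sparingly soluble HCO2Na keeps the hydride concentration low. The E isomer is also the thermodynamically preferred one, since the dihydrobenzofuranyl group then avoids H-7 of ring A.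

**Step 15**
Reactants: 24 octabenzyl ether
Product: 25 5-[(2R,3R)-5-{(E)-[(2S,3S)-2-(3,5-dihydroxyphenyl)-4,6-dihydroxy-3-(4-hydroxyphenyl)-2,3-dihydro-1H-inden-1-ylidene]methyl}-2-(4-hydroxyphenyl)-2,3-dihydro-1-benzofuran-3-yl]benzene-1,3-diol (CNP0184753.1)
Conditions: BCl3 (24 equiv), pentamethylbenzene (24 equiv), CH2Cl2, −78 °C; MeOH quench, aqueous work-up
Reagents that add atoms: none
Why: BCl3 activates each aryl benzyl ether and pentamethylbenzene traps the benzyl cation irreversibly (Lewis acid debenzylation with a cation scavenger), a non-reductive method that should spare the exocyclic alkene, with the low temperature limiting ionisation of the dihydrobenzofuran C2–O bond; no stereocentre is involved.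

**Compound list**

1 | 1,3-bis(benzyloxy)-5-bromobenzene | Brc1cc(OCc2ccccc2)cc(OCc2ccccc2)c1 | starting material
2 | 2,4-bis(benzyloxy)-6-bromobenzaldehyde | O=Cc1c(Br)cc(OCc2ccccc2)cc1OCc1ccccc1 | intermediate
3 | 4-(benzyloxy)-2-bromo-6-hydroxybenzaldehyde | O=Cc1c(O)cc(OCc2ccccc2)cc1Br | intermediate
4 | [4-(benzyloxy)phenyl]magnesium bromide (THF solution) | Br[Mg]c1ccc(OCc2ccccc2)cc1 | starting material
5 | rac-5-(benzyloxy)-2-{[4-(benzyloxy)phenyl](hydroxy)methyl}-3-bromophenol | OC(c1ccc(OCc2ccccc2)cc1)c1c(O)cc(OCc2ccccc2)cc1Br | intermediate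
6 | rac-5-(benzyloxy)-2-{[4-(benzyloxy)phenyl](4-methylbenzenesulfonyl)methyl}-3-bromophenol | Cc1ccc(cc1)S(=O)(=O)C(c1ccc(OCc2ccccc2)cc1)c1c(O)cc(OCc2ccccc2)cc1Br | intermediate
7 | rac-2-[3,5-bis(benzyloxy)phenyl]oxirane | C1OC1c1cc(OCc2ccccc2)cc(OCc2ccccc2)c1 | starting material
8 | [3,5-bis(benzyloxy)phenyl]acetaldehyde | O=CCc1cc(OCc2ccccc2)cc(OCc2ccccc2)c1 | intermediate
9 | (6Z)-3-(benzyloxy)-6-{[4-(benzyloxy)phenyl]methylidene}-5-bromocyclohexa-2,4-dien-1-one (aryl group anti to the carbonyl) | O=C1C=C(OCc2ccccc2)C=C(Br)/C1=C\c1ccc(OCc2ccccc2)cc1 | intermediate (not isolated)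
10 | (3S,4S)-7-(benzyloxy)-4-[4-(benzyloxy)phenyl]-3-[3,5-bis(benzyloxy)phenyl]-5-bromo-3,4-dihydro-2H-chromen-2-ol (trans, anomer mixture at C2) | OC1Oc2cc(OCc3ccccc3)cc(Br)c2[C@H](c2ccc(OCc3ccccc3)cc2)[C@H]1c1cc(OCc2ccccc2)cc(OCc2ccccc2)c1 | intermediate
11 | 5-(benzyloxy)-2-{(1S,2R)-1-[4-(benzyloxy)phenyl]-2-[3,5-bis(benzyloxy)phenyl]but-3-yn-1-yl}-3-bromophenol | C#C[C@H](c1cc(OCc2ccccc2)cc(OCc2ccccc2)c1)[C@@H](c1ccc(OCc2ccccc2)cc1)c1c(O)cc(OCc2ccccc2)cc1Br | intermediate (not isolated)
12 | 1,5-bis(benzyloxy)-2-{(1S,2R)-1-[4-(benzyloxy)phenyl]-2-[3,5-bis(benzyloxy)phenyl]but-3-yn-1-yl}-3-bromobenzene | C#C[C@H](c1cc(OCc2ccccc2)cc(OCc2ccccc2)c1)[C@@H](c1ccc(OCc2ccccc2)cc1)c1c(OCc2ccccc2)cc(OCc2ccccc2)cc1Br | intermediate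
13 | 5-bromo-2-fluorobenzonitrile | N#Cc1cc(Br)ccc1F | starting material
14 | [4-(benzyloxy)phenyl]methanol | OCc1ccc(OCc2ccccc2)cc1 | starting material
15 | 2-{[4-(benzyloxy)phenyl]methoxy}-5-bromobenzonitrile | N#Cc1cc(Br)ccc1OCc1ccc(OCc2ccccc2)cc1 | intermediate
16 | [3,5-bis(benzyloxy)phenyl]magnesium bromide | Br[Mg]c1cc(OCc2ccccc2)cc(OCc2ccccc2)c1 | intermediate (not isolated)
17 | [3,5-bis(benzyloxy)phenyl](2-{[4-(benzyloxy)phenyl]methoxy}-5-bromophenyl)methanimine | N=C(c1cc(OCc2ccccc2)cc(OCc2ccccc2)c1)c1cc(Br)ccc1OCc1ccc(OCc2ccccc2)cc1 | intermediate (not isolated)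
18 | {[3,5-bis(benzyloxy)phenyl](2-{[4-(benzyloxy)phenyl]methoxy}-5-bromophenyl)methylidene}hydrazine (E/Z mixture) | NN=C(c1cc(OCc2ccccc2)cc(OCc2ccccc2)c1)c1cc(Br)ccc1OCc1ccc(OCc2ccccc2)cc1 | intermediate
19 | 1,3-bis(benzyloxy)-5-[(2-{[4-(benzyloxy)phenyl]methoxy}-5-bromophenyl)(diazo)methyl]benzene | [N-]=[N+]=C(c1cc(OCc2ccccc2)cc(OCc2ccccc2)c1)c1cc(Br)ccc1OCc1ccc(OCc2ccccc2)cc1 | intermediate (not isolated)
20 | (2S,3R)-2-[4-(benzyloxy)phenyl]-3-[3,5-bis(benzyloxy)phenyl]-5-bromo-2,3-dihydro-1-benzofuran (cis) | Brc1ccc2c(c1)[C@@H](c1cc(OCc3ccccc3)cc(OCc3ccccc3)c1)[C@@H](c1ccc(OCc3ccccc3)cc1)O2 | intermediate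
21 | (2R,3R)-2-[4-(benzyloxy)phenyl]-3-[3,5-bis(benzyloxy)phenyl]-5-bromo-2,3-dihydro-1-benzofuran (trans) | Brc1ccc2c(c1)[C@@H](c1cc(OCc3ccccc3)cc(OCc3ccccc3)c1)[C@H](c1ccc(OCc3ccccc3)cc1)O2 | intermediate
22 | (2R,3R)-2-[4-(benzyloxy)phenyl]-3-[3,5-bis(benzyloxy)phenyl]-5-iodo-2,3-dihydro-1-benzofuran | Ic1ccc2c(c1)[C@@H](c1cc(OCc3ccccc3)cc(OCc3ccccc3)c1)[C@H](c1ccc(OCc3ccccc3)cc1)O2 | intermediate
23 | (2R,3R)-2-[4-(benzyloxy)phenyl]-3-[3,5-bis(benzyloxy)phenyl]-5-{(3S,4S)-4-[2,4-bis(benzyloxy)-6-bromophenyl]-4-[4-(benzyloxy)phenyl]-3-[3,5-bis(benzyloxy)phenyl]but-1-yn-1-yl}-2,3-dihydro-1-benzofuran | O(Cc1ccccc1)c1ccc(cc1)[C@H]([C@H](C#Cc1ccc2c(c1)[C@@H](c1cc(OCc3ccccc3)cc(OCc3ccccc3)c1)[C@H](c1ccc(OCc3ccccc3)cc1)O2)c1cc(OCc2ccccc2)cc(OCc2ccccc2)c1)c1c(OCc2ccccc2)cc(OCc2ccccc2)cc1Br | intermediate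
24 | (2R,3R)-5-{(E)-[(2S,3S)-4,6-bis(benzyloxy)-3-[4-(benzyloxy)phenyl]-2-[3,5-bis(benzyloxy)phenyl]-2,3-dihydro-1H-inden-1-ylidene]methyl}-2-[4-(benzyloxy)phenyl]-3-[3,5-bis(benzyloxy)phenyl]-2,3-dihydro-1-benzofuran | O(Cc1ccccc1)c1ccc(cc1)[C@H]1c2c(OCc3ccccc3)cc(OCc3ccccc3)cc2/C(=C/c2ccc3c(c2)[C@@H](c2cc(OCc4ccccc4)cc(OCc4ccccc4)c2)[C@H](c2ccc(OCc4ccccc4)cc2)O3)[C@@H]1c1cc(OCc2ccccc2)cc(OCc2ccccc2)c1 | intermediate
25 | 5-[(2R,3R)-5-{(E)-[(2S,3S)-2-(3,5-dihydroxyphenyl)-4,6-dihydroxy-3-(4-hydroxyphenyl)-2,3-dihydro-1H-inden-1-ylidene]methyl}-2-(4-hydroxyphenyl)-2,3-dihydro-1-benzofuran-3-yl]benzene-1,3-diol (CNP0184753.1) | Oc1ccc([C@H]2c3c(O)cc(O)cc3/C(=C/c3ccc4c(c3)[C@@H](c3cc(O)cc(O)c3)[C@H](c3ccc(O)cc3)O4)[C@@H]2c2cc(O)cc(O)c2)cc1 | target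

**Step count.** Total: 15 steps. Longest linear sequence: 9 steps (steps 1, 2, 3, 4, 6, 7, 13, 14, 15).

**Steps most likely to fail, with fallbacks**

Step 6. The risk is poor facial control at the benzhydryl carbon, because the bromine beside the methide perturbs the geometry of the o-quinone methide, together with loss of the arylacetaldehyde to self-condensation. The fallback sets out from 8 and 6 and moves the nucleophile to the carboxylic acid oxidation level. Pinnick oxidation of 8 (NaClO2, NaH2PO4, 2-methylbut-2-ene) should give [3,5-bis(benzyloxy)phenyl]acetic acid F1. Pivaloyl chloride and iPr2NEt convert it into the mixed anhydride [3,5-bis(benzyloxy)phenyl]acetic pivalic anhydride F2. A chiral isothiourea (HyperBTM, the enantiomer that gives the 3S,4S series) turns F2 into a C1-ammonium enolate, which should add to o-quinone methide 9 (from 6 with Cs2CO3) and lactonise to (3S,4S)-7-(benzyloxy)-4-[4-(benzyloxy)phenyl]-3-[3,5-bis(benzyloxy)phenyl]-5-bromo-3,4-dihydro-2H-chromen-2-one F3. DIBAL-H at −78 °C reduces F3 to lactol 10, where the route resumes.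

Step 7. The risk is epimerisation of the aryl-bearing α-carbon of the ring-opened aldehyde under carbonate/methanol before the homologation occurs. The fallback sets out from 10 and avoids a basic protic medium. Stork–Zhao olefination with the ylide from (iodomethyl)triphenylphosphonium iodide and NaHMDS (THF, −78 °C) should give 5-(benzyloxy)-2-{(1S,2R,3Z)-1-[4-(benzyloxy)phenyl]-2-[3,5-bis(benzyloxy)phenyl]-4-iodobut-3-en-1-yl}-3-bromophenol F4. Anti-elimination of hydrogen iodide from F4 with NaHMDS (−78 → 0 °C) gives the phenoxide of 11, and benzyl bromide/DMF in the same flask returns the route at 12.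

Step 14. The risk is formate reduction of the arylpalladium bromide before it reaches the alkyne (hydrodebromination), or loss of alkene geometry through isomerisation of the aryl-substituted vinylpalladium intermediate. The fallback sets out from 12 and 22 and replaces the hydride-terminated alkyne cyclisation by a classical Heck reaction of an E-alkene. Hydroboration of 12 with pinacolborane (Cp2Zr(H)Cl, 10 mol %, Et3N, 60 °C) should give 2-[(1E,3S,4S)-4-[2,4-bis(benzyloxy)-6-bromophenyl]-4-[4-(benzyloxy)phenyl]-3-[3,5-bis(benzyloxy)phenyl]but-1-en-1-yl]-4,4,5,5-tetramethyl-1,3,2-dioxaborolane F5. Iodide-selective Suzuki–Miyaura coupling of F5 with 22 (Pd(PPh3)4, K3PO4, THF/H2O, 50 °C) gives (2R,3R)-2-[4-(benzyloxy)phenyl]-3-[3,5-bis(benzyloxy)phenyl]-5-[(1E,3S,4S)-4-[2,4-bis(benzyloxy)-6-bromophenyl]-4-[4-(benzyloxy)phenyl]-3-[3,5-bis(benzyloxy)phenyl]but-1-en-1-yl]-2,3-dihydro-1-benzofuran F6. Heck cyclisation of F6 (Pd(OAc)2, P(o-tol)3, Ag2CO3, MeCN, 80 °C) proceeds by 5-exo-trig syn-carbopalladation and syn β-hydride elimination of the only β-hydrogen, which again places the aryl group trans to ring A, with the silver salt suppressing double bond migration; the route is rejoined at 24.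

**Further compounds**

F1 | step 6 | [3,5-bis(benzyloxy)phenyl]acetic acid | OC(=O)Cc1cc(OCc2ccccc2)cc(OCc2ccccc2)c1
F2 | step 6 | [3,5-bis(benzyloxy)phenyl]acetic pivalic anhydride | CC(C)(C)C(=O)OC(=O)Cc1cc(OCc2ccccc2)cc(OCc2ccccc2)c1
F3 | step 6 | (3S,4S)-7-(benzyloxy)-4-[4-(benzyloxy)phenyl]-3-[3,5-bis(benzyloxy)phenyl]-5-bromo-3,4-dihydro-2H-chromen-2-one | O=C1Oc2cc(OCc3ccccc3)cc(Br)c2[C@H](c2ccc(OCc3ccccc3)cc2)[C@H]1c1cc(OCc2ccccc2)cc(OCc2ccccc2)c1
F4 | step 7 | 5-(benzyloxy)-2-{(1S,2R,3Z)-1-[4-(benzyloxy)phenyl]-2-[3,5-bis(benzyloxy)phenyl]-4-iodobut-3-en-1-yl}-3-bromophenol | I/C=C\[C@H](c1cc(OCc2ccccc2)cc(OCc2ccccc2)c1)[C@@H](c1ccc(OCc2ccccc2)cc1)c1c(O)cc(OCc2ccccc2)cc1Br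
F5 | step 14 | 2-[(1E,3S,4S)-4-[2,4-bis(benzyloxy)-6-bromophenyl]-4-[4-(benzyloxy)phenyl]-3-[3,5-bis(benzyloxy)phenyl]but-1-en-1-yl]-4,4,5,5-tetramethyl-1,3,2-dioxaborolane | Brc1cc(OCc2ccccc2)cc(OCc2ccccc2)c1[C@H](c1ccc(OCc2ccccc2)cc1)[C@@H](c1cc(OCc2ccccc2)cc(OCc2ccccc2)c1)/C=C/B1OC(C)(C)C(C)(C)O1
F6 | step 14 | (2R,3R)-2-[4-(benzyloxy)phenyl]-3-[3,5-bis(benzyloxy)phenyl]-5-[(1E,3S,4S)-4-[2,4-bis(benzyloxy)-6-bromophenyl]-4-[4-(benzyloxy)phenyl]-3-[3,5-bis(benzyloxy)phenyl]but-1-en-1-yl]-2,3-dihydro-1-benzofuran | Brc1cc(OCc2ccccc2)cc(OCc2ccccc2)c1[C@H](c1ccc(OCc2ccccc2)cc1)[C@@H](c1cc(OCc2ccccc2)cc(OCc2ccccc2)c1)/C=C/c1ccc2c(c1)[C@@H](c1cc(OCc3ccccc3)cc(OCc3ccccc3)c1)[C@H](c1ccc(OCc3ccccc3)cc1)O2
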